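## Retrosynthetic overview

1. The target comes from its primary TBS ether. The methacrylate is installed with inversion (Mitsunobu) on the (1S)-homoallylic alcohol.
2. Key C–C bond: lactone β-carbon to the carbinol carbon. It is made from a β,γ-unsaturated aldehyde and a chiral 3-(bromomethyl)butenolide via an allylchromium in which the butenolide β-carbon, normally an acceptor site, acts as the donor. The same step sets both new stereocentres and creates the exocyclic methylene.
3. Ring order: the only ring (the butenolide) is closed first by ring-closing metathesis of a 2-(bromomethyl)acrylate of an (S)-dienol. It is carried through unchanged; only its double bond transposes in the key step.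
4. The (S)-dienol comes from propargyl alcohol (carboalumination–iodination, coupling with acrolein, lipase resolution that also installs the acetate). The aldehyde comes from (E)-3-methylpent-2-en-4-yn-1-ol (silylation, hydroboration–oxidation).

Assumption: (E)-3-methylpent-2-en-4-yn-1-ol (the trans isomer of the vitamin A C6 building block) is taken as a cheap commercial starting material; lactone positions are given in oxolane numbering.

## Route

Step 1
Reactants: 1 prop-2-yn-1-ol
Product: 3 (E)-3-iodo-2-methylprop-2-en-1-ol, via alkenylalane 2 (not isolated)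
Conditions: AlMe3 (3 equiv), Cp2ZrCl2 (25 mol %), CH2Cl2, 0 °C to rt; then I2, THF, −30 to 0 °C; aq. K2CO3
Reagents that add atoms: trimethylaluminium C[Al](C)C; iodine II
Why: Negishi zirconium-catalysed carboalumination adds Me and Al syn across the alkyne (methyl on the internal carbon), and iodinolysis of the C–Al bond with retention fixes the (E)-trisubstituted alkene.

Step 2
Reactants: 3 (E)-3-iodo-2-methylprop-2-en-1-ol; 4 acrolein
Product: 6 racemic (E)-2-methylhexa-2,5-diene-1,4-diol, via alkenylchromium dichloride 5 (not isolated)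
Conditions: CrCl2 (4 equiv), NiCl2 (2 mol %), DMSO, rt
Reagents that add atoms: none
Why: Nozaki–Hiyama–Kishi coupling: the alkenyl iodide is converted, with retention of geometry, into an alkenyl species of trivalent chromium that adds 1,2 to acrolein and tolerates the free OH; the new carbinol is racemic and is resolved in step 3.

Step 3
Reactants: 6 racemic (E)-2-methylhexa-2,5-diene-1,4-diol
Product: 7 (2E,4S)-4-hydroxy-2-methylhexa-2,5-dien-1-yl acetate
Conditions: Novozym 435 (immobilised Candida antarctica lipase B), vinyl acetate (3 equiv), MTBE, 30 °C, stopped at ca. 50 % acylation of the secondary OH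
Reagents that add atoms: vinyl acetate C=COC(C)=O
Why: Lipase-catalysed transesterification with kinetic resolution: the primary OH of both enantiomers is acetylated fast, then only the (R)-secondary alcohol is acylated (vinyl as medium group, trisubstituted alkenyl as large group, Kazlauskas rule), leaving the (4S)-monoacetate that carries the future lactone C2 stereocentre.

Step 4
Reactants: 7 (2E,4S)-4-hydroxy-2-methylhexa-2,5-dien-1-yl acetate; 8 2-(bromomethyl)prop-2-enoic acid
Product: 10 (3S,4E)-6-acetoxy-5-methylhexa-1,4-dien-3-yl 2-(bromomethyl)prop-2-enoate, via O-acylisourea 9 (not isolated)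
Conditions: DIC, DMAP (5 mol %), CH2Cl2, −10 to 0 °C
Reagents that add atoms: none
Why: Steglich-type carbodiimide esterification; the carbinol C–O bond is untouched so configuration is retained, and low temperature with little DMAP limits attack on the allylic bromide.

Step 5
Reactants: 10 (3S,4E)-6-acetoxy-5-methylhexa-1,4-dien-3-yl 2-(bromomethyl)prop-2-enoate
Product: 11 (E)-3-[(2R)-4-(bromomethyl)-5-oxo-2,5-dihydrofuran-2-yl]-2-methylprop-2-en-1-yl acetate
Conditions: second-generation Grubbs catalyst (H2IMes)(PCy3)Cl2Ru=CHPh (5 mol %), 1,4-benzoquinone (10 mol %), CH2Cl2 (5 mM), 40 °C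
Reagents that add atoms: none
Why: Ring-closing metathesis: the catalyst loads on the terminal vinyl group and closes onto the 1,1-disubstituted acrylate to give the butenolide with loss of ethylene, the trisubstituted alkene and the bromide being spectators; the stereocentre is not involved (S becomes R only through a priority change).

Step 6
Reactants: 12 (E)-3-methylpent-2-en-4-yn-1-ol
Product: 13 tert-butyl(dimethyl){[(E)-3-methylpent-2-en-4-yn-1-yl]oxy}silane
Conditions: TBSCl, Et3N, DMAP (5 mol %), CH2Cl2, 0 °C to rt
Reagents that add atoms: tert-butyldimethylsilyl chloride CC(C)(C)[Si](C)(C)Cl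
Why: Standard silylation of the primary allylic alcohol, giving a group that survives the organochromium and Mitsunobu steps and is removed last.

Step 7
Reactants: 13 tert-butyl(dimethyl){[(E)-3-methylpent-2-en-4-yn-1-yl]oxy}silane
Product: 16 (E)-5-[tert-butyl(dimethyl)silyl]oxy-3-methylpent-3-enal, via dienylborane 14 (not isolated), via dienol 15 (not isolated)
Conditions: Cy2BH (from BH3·SMe2 and cyclohexene, 1.05 equiv), THF, 0 °C; then H2O2, pH 7 phosphate buffer, 0 °C; used crude at once
Reagents that add atoms: hydrogen peroxide OO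
Why: Anti-Markovnikov hydroboration of the terminal alkyne by the bulky dialkylborane followed by oxidation gives the dienol, which is protonated kinetically at the α-carbon to the β,γ-unsaturated aldehyde; neutral buffer keeps the alkene out of conjugation and the (E) geometry is inherited.

Step 8
Reactants: 11 (E)-3-[(2R)-4-(bromomethyl)-5-oxo-2,5-dihydrofuran-2-yl]-2-methylprop-2-en-1-yl acetate; 16 (E)-5-[tert-butyl(dimethyl)silyl]oxy-3-methylpent-3-enal
Product: 18 (E)-3-[(2R,3R)-3-[(1S,3E)-5-[tert-butyl(dimethyl)silyl]oxy-1-hydroxy-3-methylpent-3-en-1-yl]-4-methylidene-5-oxooxolan-2-yl]-2-methylprop-2-en-1-yl acetate, via allylchromium dichloride 17 (not isolated)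
Conditions: CrCl2 (3 equiv), THF, 0 °C to rt, 11 and 16 (1.3 equiv) added together; pH 7 buffer work-up
Reagents that add atoms: none
Why: Nozaki–Hiyama (Barbier-type) allylation in which CrCl2 turns the allylic bromide into an allylchromium whose reacting γ-carbon is the β-carbon of the butenolide (a homoenolate-type donor at a normally electrophilic position); it adds to the aldehyde carbon through a closed chair transition state on the face anti to the C2 alkenyl group (3R, trans to 2R), and the ring-locked allyl geometry with the aldehyde chain equatorial gives the anti adduct (1S) while the double bond moves to the exocyclic position.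

Step 9
Reactants: 18 the (1S)-alcohol from step 8; 19 2-methylprop-2-enoic acid
Product: 21 (1R,3E)-1-[(2R,3R)-2-[(E)-3-acetoxy-2-methylprop-1-en-1-yl]-4-methylidene-5-oxooxolan-3-yl]-5-[tert-butyl(dimethyl)silyl]oxy-3-methylpent-3-en-1-yl 2-methylprop-2-enoate, via alkoxyphosphonium methacrylate 20 (not isolated)
Conditions: PPh3 (1.5 equiv) and DIAD (1.5 equiv) premixed in toluene at 0 °C, then 19 (2 equiv) and 18, BHT (trace), 0 °C to rt
Reagents that add atoms: none
Why: Mitsunobu esterification: the alcohol is activated as an alkoxyphosphonium ion and displaced by methacrylate in an SN2 reaction, inverting the carbinol from S to R while installing the ester; premixing avoids free PPh3 adding to the α-methylene lactone.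

Step 10
Reactants: 21 the silyl-protected methacrylate from step 9
Product: 22 (1R,3E)-1-[(2R,3R)-2-[(E)-3-acetoxy-2-methylprop-1-en-1-yl]-4-methylidene-5-oxooxolan-3-yl]-5-hydroxy-3-methylpent-3-en-1-yl 2-methylprop-2-enoate (CNP0323189.1)
Conditions: HF·pyridine, THF/pyridine, 0 °C
Reagents that add atoms: none
Why: Fluoride-mediated desilylation of the primary allylic silyl ether under buffered conditions that leave the acetate, the methacrylate and the α-methylene lactone intact; no stereocentre is touched.

## Compound list

1 | prop-2-yn-1-ol | C#CCO | starting material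
2 | (E)-alkenyl(dimethyl)alane of the dimethylaluminium alkoxide of 2-methylprop-2-en-1-ol | C[Al](C)/C=C(\C)CO[Al](C)C | intermediate
3 | (E)-3-iodo-2-methylprop-2-en-1-ol | OC/C(C)=C/I | intermediate
4 | acrolein | C=CC=O | starting material
5 | [(E)-3-hydroxy-2-methylprop-1-en-1-yl]chromium dichloride (trivalent chromium) | OC/C(C)=C/[Cr](Cl)Cl | intermediate
6 | racemic (E)-2-methylhexa-2,5-diene-1,4-diol | C=CC(O)/C=C(\C)CO | intermediate
7 | (2E,4S)-4-hydroxy-2-methylhexa-2,5-dien-1-yl acetate | C=C[C@H](O)/C=C(\C)COC(C)=O | intermediate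
8 | 2-(bromomethyl)prop-2-enoic acid | C=C(CBr)C(=O)O | starting material
9 | O-acylisourea from 8 and DIC | C=C(CBr)C(=O)OC(=NC(C)C)NC(C)C | intermediate
10 | (3S,4E)-6-acetoxy-5-methylhexa-1,4-dien-3-yl 2-(bromomethyl)prop-2-enoate | C=C[C@H](OC(=O)C(=C)CBr)/C=C(\C)COC(C)=O | intermediate
11 | (E)-3-[(2R)-4-(bromomethyl)-5-oxo-2,5-dihydrofuran-2-yl]-2-methylprop-2-en-1-yl acetate | O=C1O[C@@H](C=C1CBr)/C=C(\C)COC(C)=O | intermediate
12 | (E)-3-methylpent-2-en-4-yn-1-ol | C#C/C(C)=C/CO | starting material
13 | tert-butyl(dimethyl){[(E)-3-methylpent-2-en-4-yn-1-yl]oxy}silane | C#C/C(C)=C/CO[Si](C)(C)C(C)(C)C | intermediate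
14 | dicyclohexyl[(1E,3E)-5-(tert-butyldimethylsilyloxy)-3-methylpenta-1,3-dien-1-yl]borane | C1CCCCC1B(C1CCCCC1)/C=C/C(C)=C/CO[Si](C)(C)C(C)(C)C | intermediate
15 | (1E,3E)-5-(tert-butyldimethylsilyloxy)-3-methylpenta-1,3-dien-1-ol | O/C=C/C(C)=C/CO[Si](C)(C)C(C)(C)C | intermediate
16 | (E)-5-[tert-butyl(dimethyl)silyl]oxy-3-methylpent-3-enal | O=CC/C(C)=C/CO[Si](C)(C)C(C)(C)C | intermediate
17 | {[(5R)-5-[(E)-3-acetoxy-2-methylprop-1-en-1-yl]-2-oxo-2,5-dihydrofuran-3-yl]methyl}chromium dichloride (trivalent chromium) | Cl[Cr](Cl)CC1=C[C@@H](/C=C(\C)COC(C)=O)OC1=O | intermediate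
18 | (E)-3-[(2R,3R)-3-[(1S,3E)-5-[tert-butyl(dimethyl)silyl]oxy-1-hydroxy-3-methylpent-3-en-1-yl]-4-methylidene-5-oxooxolan-2-yl]-2-methylprop-2-en-1-yl acetate | O[C@@H](C/C(C)=C/CO[Si](C)(C)C(C)(C)C)[C@H]1C(=C)C(=O)O[C@@H]1/C=C(\C)COC(C)=O | intermediate
19 | 2-methylprop-2-enoic acid (methacrylic acid) | C=C(C)C(=O)O | starting material
20 | alkoxy(triphenyl)phosphonium methacrylate derived from 18 | C=C(C)C(=O)[O-].c1ccccc1[P+](c1ccccc1)(c1ccccc1)O[C@@H](C/C(C)=C/CO[Si](C)(C)C(C)(C)C)[C@H]1C(=C)C(=O)O[C@@H]1/C=C(\C)COC(C)=O | intermediate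
21 | (1R,3E)-1-[(2R,3R)-2-[(E)-3-acetoxy-2-methylprop-1-en-1-yl]-4-methylidene-5-oxooxolan-3-yl]-5-[tert-butyl(dimethyl)silyl]oxy-3-methylpent-3-en-1-yl 2-methylprop-2-enoate | C=C(C)C(=O)O[C@H](C/C(C)=C/CO[Si](C)(C)C(C)(C)C)[C@H]1C(=C)C(=O)O[C@@H]1/C=C(\C)COC(C)=O | intermediate
22 | (1R,3E)-1-[(2R,3R)-2-[(E)-3-acetoxy-2-methylprop-1-en-1-yl]-4-methylidene-5-oxooxolan-3-yl]-5-hydroxy-3-methylpent-3-en-1-yl 2-methylprop-2-enoate | C=C(C)C(=O)O[C@H](C/C(C)=C/CO)[C@H]1C(=C)C(=O)O[C@@H]1/C=C(\C)COC(C)=O | target

## Step count and risks

Total step count: 10. Longest linear sequence: 8 steps (steps 1–5, then 8–10); the aldehyde arm is 2 steps (6–7).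

The three steps most likely to fail:

Step 8 (chromium allylation). The face selectivity anti to the C2 substituent should be high, but the anti/syn ratio at the carbinol rests on a chair model for a ring-locked allylchromium that I have derived rather than taken from a measured case. Aldehyde 16 can also slip into conjugation, and the chromium alkoxide could translactonise. The fallback sets out from 11 (with 16) and changes the mechanism to an open transition state. Bromide 11 is stannylated with hexabutylditin and Pd2(dba)3 (zerovalent palladium) in THF to the tributyl allylstannane F1. F1 is added to 16 with BF3·OEt2 in CH2Cl2 at −78 °C, where the antiperiplanar open transition state favours the syn adduct, the (1R)-alcohol F2. F2 is acylated without inversion (methacrylic anhydride, Et3N, DMAP, CH2Cl2, 0 °C), and the route is rejoined at 21, so step 9 is not needed.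

Step 9 (Mitsunobu with inversion). The carbinol is flanked by a branched ring carbon and an allylic methylene, so elimination to a conjugated diene or sluggish displacement is possible. The fallback sets out from 18 and replaces the redox condensation by a two-stage sulfonate displacement. Alcohol 18 is converted with ClCH2SO2Cl and pyridine at 0 °C into the (1S)-chloromethanesulfonate F3. F3 is displaced with inversion by caesium methacrylate CsO2CC(CH3)=CH2 and 18-crown-6 in toluene at 60 °C, coming back to the route at 21.

Step 7 (hydroboration–oxidation to a β,γ-unsaturated aldehyde). Over-hydroboration of the dienylborane or isomerisation of the aldehyde into conjugation during oxidation would lower the yield. The fallback sets out from 13 and reaches the aldehyde through an alcohol instead of an enol. Enyne 13 is semi-hydrogenated (H2, Pd/CaCO3 poisoned with Pb(OAc)2 and quinoline) to the diene F4. The terminal vinyl group of F4 is hydroborated with 9-BBN and oxidised (H2O2, NaOH) to the homoallylic alcohol F5. F5 is oxidised with Dess–Martin periodinane buffered with NaHCO3, coming back to the route at 16.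

Further compounds
F1 | step 8 | tributyl{[(5R)-5-[(E)-3-acetoxy-2-methylprop-1-en-1-yl]-2-oxo-2,5-dihydrofuran-3-yl]methyl}stannane | CCCC[Sn](CCCC)(CCCC)CC1=C[C@@H](/C=C(\C)COC(C)=O)OC1=O
F2 | step 8 | (E)-3-[(2R,3R)-3-[(1R,3E)-5-[tert-butyl(dimethyl)silyl]oxy-1-hydroxy-3-methylpent-3-en-1-yl]-4-methylidene-5-oxooxolan-2-yl]-2-methylprop-2-en-1-yl acetate | O[C@H](C/C(C)=C/CO[Si](C)(C)C(C)(C)C)[C@H]1C(=C)C(=O)O[C@@H]1/C=C(\C)COC(C)=O
F3 | step 9 | (1S)-chloromethanesulfonate of alcohol 18 | ClCS(=O)(=O)O[C@@H](C/C(C)=C/CO[Si](C)(C)C(C)(C)C)[C@H]1C(=C)C(=O)O[C@@H]1/C=C(\C)COC(C)=O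
F4 | step 7 | tert-butyl(dimethyl){[(E)-3-methylpenta-2,4-dien-1-yl]oxy}silane | C=C/C(C)=C/CO[Si](C)(C)C(C)(C)C
F5 | step 7 | (E)-5-[tert-butyl(dimethyl)silyl]oxy-3-methylpent-3-en-1-ol | OCC/C(C)=C/CO[Si](C)(C)C(C)(C)C
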